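D.X is what I want at the end of each flask: the first step below makes it and the second step uses it up.

    D + X → D.X, rate k1*[D]^1.5*[X]^0.5 (k1 = 0.0851 /M/s, Ea1 = 55.0 kJ/mol)
    X + D.X → X.D.X (k2 = 0.00324 /M/s, Ea2 = 66.0 kJ/mol)
    X → G (k3 = 4.06 × 10⁻⁶ /s, Ea3 = 97.0 kJ/mol)
    (constants at 35 °C)

- epsilon: D 0.050 M; X 0.0600 M; temperature 35 °C; time 15 min
- theta: D 0.050 M; X 0.0600 M; temperature 10 °C; time 15 min

- which flask leads in amount of D.X, in percent of the D charged ("all alike" within 1.5 percentage points) (epsilon / theta / all alike)
- how much D.X is there at the end, in percent of the D charged: epsilon
- how much D.X is there at the end, in percent of the D charged: theta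

- all constants are for 35 °C and move with temperature by the activation energies

1. The powers in the first step's rate add up to 2, so each D reacts at a pace set by one concentration, the square root of D times X. It starts at 0.0548 M.

2. I count in fractions: f is the D left of its charge, x the X left of its own. The first-step clock τ is one over the first rate constant times that starting concentration, 3.58 min in epsilon. Setting x equal to f makes the step plain second order, and f is one over one plus t/τ. D is the limiting reagent, so x stays above f and this reckoning leaves D too high.

3. This is the fastest rung. In epsilon, 15 min is 4.20 clocks, so f is 19.2 %. Theta's first step is 6.7 times slower, so its clock is 23.8 min, longer than the run. That makes 0.630 clocks, and f in theta is 61.3 %.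

4. Next comes the clock of D.X at full X, 85.7 min in epsilon and 13.9 h in theta. Each is longer than that flask's first-step clock , so D.X piles up before it goes on.

5. The slowest rung is X going to G, with a clock of 68.4 h in epsilon, and 28 times longer in theta.

6. So my clock has 80.8 % of the D used in epsilon and 38.7 % in theta, and I take these as my estimates of D.X, with epsilon ahead. They are rough: the clock understates the D used, while the second step takes D.X away, so the two errors pull in opposite directions.

7. The forecast gives 78.4 % for epsilon and 39 % for theta, with epsilon leading, and starts from this: “Step 1 integrates exactly if X − D stays at a = 0.01 M”. Its epsilon figure is lower than my 80.8 %.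

The flasks give 78.4 % of D.X in epsilon and 39.0 % in theta, so epsilon leads, and D in theta reads 60.7 % against the 61.3 % from my clock. In theta, X goes into D.X 140 times as fast as into X.D.X at 5.75 min, and 52 times as fast at 15.0 min, when X.D.X reads 0.310 %. The same theta flask read at 1.0 h is 2.52 clocks along, which gives f as 28.4 %; it holds D at 26.6 % and D.X at 71.6 %.

The numbers of this flask are made up; no experiment stands behind them.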